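Numbering the core as bicyclo[3.2.1]oct-3-ene-2,8-dione (C1 H-bridgehead, C2=O, C3–OMe, C4=CH, C5 allyl bridgehead, C6–Me, C7–aryl, C8=O), the route exploits the cyclopentanone ring C8–C5–C6–C7–C1, whose carbonyl C8 lies between quaternary C5 and C1: C8–C5 is made by a ketene adding across a C5=C4 alkene. One photochemical operation (Wolff shift of C7, then crossed [2+2]) forges C5–C8 and a sacrificial C1–C4 bond, closing a bicyclo[2.1.1]hexan-5-one and fixing C5. The precursor is an acyclic α-diazoketone carrying the C6/C7 stereodiad, an (E)-trisubstituted C5=C4 alkene and a CH(OMe)C(O)N(OMe)Me arm on C4; base later moves C1 from C4 to C2.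

Key step: step 9

Remark on numbering: all intermediates carry the atom numbers C1–C8 of the final core.
Remark on design (assumption): the C2 acyl group is carried as an N-methoxy-N-methylamide (same carbon skeleton as an alkyl ester), because it is less C–H acidic than the arylacetate in step 7 and holds the acylation product as a chelate in step 10; C3 is formed as its R epimer and is erased in step 10.

Step 1
Reactants: 1 but-2-yn-1-ol; 2 allylmagnesium bromide
Product: 4 (2E)-2-(prop-2-en-1-yl)but-2-en-1-ol, via vinylmagnesium chelate 3 (not isolated)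
Conditions: 2 (3 equiv), Et2O, reflux; then aq. NH4Cl, 0 °C
Reagents that add atoms: none
Why: Hydroxyl-directed carbomagnesiation of a propargylic alcohol delivers allyl to the proximal alkyne carbon anti to the new C–Mg bond, which is held in the five-membered chelate 3, so protonolysis leaves methyl cis to allyl (E alkene only).

Step 2
Reactants: 4 (2E)-2-(prop-2-en-1-yl)but-2-en-1-ol
Product: 5 (2E)-2-(prop-2-en-1-yl)but-2-enal
Conditions: activated MnO2 (excess), CH2Cl2, 23 °C
Reagents that add atoms: none
Why: Allylic oxidation with MnO2 is selective for the primary allylic alcohol and neutral, so neither the alkene geometry nor the skipped diene should be disturbed.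

Step 3
Reactants: 6 (4R)-4-benzyl-1,3-oxazolidin-2-one; 7 methoxyacetyl chloride
Product: 8 (4R)-4-benzyl-3-(methoxyacetyl)-1,3-oxazolidin-2-one
Conditions: n-BuLi, THF, −78 °C; then 7, −78 → 0 °C
Reagents that add atoms: none
Why: N-Acylation of the lithiated oxazolidinone by an acid chloride is the standard way to load this auxiliary.

Step 4
Reactants: 8 (4R)-4-benzyl-3-(methoxyacetyl)-1,3-oxazolidin-2-one; 5 (2E)-2-(prop-2-en-1-yl)but-2-enal
Product: 10 (4R)-4-benzyl-3-[(2R,3S,4E)-3-hydroxy-2-methoxy-4-(prop-2-en-1-yl)hex-4-enoyl]-1,3-oxazolidin-2-one, via Z boron enolate 9 (not isolated)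
Conditions: Bu2BOTf, Et3N, CH2Cl2, −78 → 0 °C; then 5, −78 → 0 °C; pH 7 buffer, MeOH, 30% H2O2, 0 °C
Reagents that add atoms: none
Why: Evans syn-aldol reaction, in which the Z boron enolate 9 adds through a closed chair (Zimmerman–Traxler) transition state on the enolate face remote from the benzyl group, setting C4 (S) and C3 (R) together; α-branched enals are good acceptors and react only at the carbonyl.

Step 5
Reactants: 10 (4R)-4-benzyl-3-[(2R,3S,4E)-3-hydroxy-2-methoxy-4-(prop-2-en-1-yl)hex-4-enoyl]-1,3-oxazolidin-2-one
Product: 11 (2R,3S,4E)-3-hydroxy-N,2-dimethoxy-N-methyl-4-(prop-2-en-1-yl)hex-4-enamide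
Conditions: MeNHOMe·HCl, Me3Al, CH2Cl2, −20 → 0 °C; aq. Rochelle salt
Reagents that add atoms: N,O-dimethylhydroxylamine hydrochloride, CNOC.Cl
Why: Transamination of the imide by the aluminium amide (Weinreb amide formation) is directed by the free β-hydroxyl, runs below 0 °C without retro-aldol or epimerisation and returns the auxiliary.

Step 6
Reactants: 11 (2R,3S,4E)-3-hydroxy-N,2-dimethoxy-N-methyl-4-(prop-2-en-1-yl)hex-4-enamide; 12 (3,4-dimethoxyphenyl)acetic acid
Product: 13 (2R,3S,4E)-2-methoxy-1-[methoxy(methyl)amino]-1-oxo-4-(prop-2-en-1-yl)hex-4-en-3-yl (3,4-dimethoxyphenyl)acetate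
Conditions: DCC, DMAP (cat.), CH2Cl2, 0 → 23 °C
Reagents that add atoms: none
Why: Steglich esterification acylates the hindered secondary allylic alcohol under neutral conditions that do not affect C3 or C4.

Step 7
Reactants: 13 (2R,3S,4E)-2-methoxy-1-[methoxy(methyl)amino]-1-oxo-4-(prop-2-en-1-yl)hex-4-en-3-yl (3,4-dimethoxyphenyl)acetate
Product: 16 (2S,3R,4E,6R)-2-(3,4-dimethoxyphenyl)-6-methoxy-7-[methoxy(methyl)amino]-3-methyl-7-oxo-4-(prop-2-en-1-yl)hept-4-enoic acid, via silyl ketene acetal 14 (not isolated), via trimethylsilyl ester 15 (not isolated)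
Conditions: LiHMDS (1.15 equiv), THF, −78 °C; TMSCl/Et3N, −78 → 23 °C; then 1 M HCl
Reagents that add atoms: none
Why: Ireland–Claisen rearrangement, in which the amide base deprotonates only the arylacetate (about six pKa units more acidic than the amide α-C–H, so no β-elimination), the aryl-stabilised ester enolate forms with aryl cis to the metal-bound oxygen, and the chair transition state with the C4 substituent equatorial relays C4 (S) into C7 (S) and C6 (R) (2,3-syn) while forming the E C5=C4 alkene.

Step 8
Reactants: 16 (2S,3R,4E,6R)-2-(3,4-dimethoxyphenyl)-6-methoxy-7-[methoxy(methyl)amino]-3-methyl-7-oxo-4-(prop-2-en-1-yl)hept-4-enoic acid; 17 diazomethane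
Product: 19 (2R,3E,5R,6S)-8-diazo-6-(3,4-dimethoxyphenyl)-N,2-dimethoxy-N,5-dimethyl-7-oxo-4-(prop-2-en-1-yl)oct-3-enamide, via acid chloride 18 (not isolated)
Conditions: 1-chloro-N,N,2-trimethylprop-1-en-1-amine, CH2Cl2, 0 → 23 °C; then CH2N2 (3 equiv), Et2O, 0 °C
Reagents that add atoms: none
Why: Acylation of diazomethane by an acid chloride made under neutral conditions (first stage of an Arndt–Eistert homologation); no tertiary amine is present, so the α-aryl centre C7 should not be lost through ketene formation, and a second equivalent of diazomethane removes HCl.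

Step 9
Reactants: 19 (2R,3E,5R,6S)-8-diazo-6-(3,4-dimethoxyphenyl)-N,2-dimethoxy-N,5-dimethyl-7-oxo-4-(prop-2-en-1-yl)oct-3-enamide
Product: 21 (2R)-2-[(1S,2R,3R,4R,6R)-3-(3,4-dimethoxyphenyl)-2-methyl-5-oxo-1-(prop-2-en-1-yl)bicyclo[2.1.1]hexan-6-yl]-N,2-dimethoxy-N-methylacetamide (aryl syn to the carbonyl bridge, methyl syn to the substituted bridge, side chain anti to the C6–C7 bridge), via ketene 20 (not isolated)
Conditions: hν (365 nm), degassed PhMe (5 mM), 23 °C; then 80 °C in the dark
Reagents that add atoms: none
Why: Excitation of 19 expels N2 and C7 shifts with retention from the carbonyl carbon to the carbene carbon (Wolff rearrangement) to give aldoketene 20, which on warming adds thermally and asynchronously across the C5=C4 alkene, C8 to C5 and C1 to C4. The closest known reaction type is the intramolecular ketene–alkene [2+2] cycloaddition of photochemically generated ketenes joined by a two-atom tether to a 1,1-disubstituted alkene carbon, which gives bicyclo[2.1.1]hexan-5-ones. The cyclopentanone (C8–C1–C7–C6–C5) closes in the 5-exo sense by attack of the ketene carbonyl carbon on the proximal alkene carbon and the cyclobutanone (C8–C5–C4–C1) closes in the crossed sense; the fused alternative would need a bicyclo[2.2.0]hexanone and is excluded by the short tether, although the crossed mode puts the developing positive charge on C4 and therefore needs heat. C4 is fixed by the alkene geometry (suprafacial addition keeps the side chain trans to C6, away from the C6–C7 bridge), and C1 and C5 are fixed together by the alkene face, which the C6/C7 stereocentres control: the transition state that places the aryl group beside the substituent-free ketene carbon C8 and the methyl group beside C4–H is the less crowded one. The step needs crossed regiochemistry (tether), this diastereoface (C6/C7), reaction at the trisubstituted alkene and not at the allyl group (five- against seven-membered closure) and rearrangement before carbene addition (direct, metal-free irradiation at a wavelength the product ketone does not absorb).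

Step 10
Reactants: 21 (2R)-2-[(1S,2R,3R,4R,6R)-3-(3,4-dimethoxyphenyl)-2-methyl-5-oxo-1-(prop-2-en-1-yl)bicyclo[2.1.1]hexan-6-yl]-N,2-dimethoxy-N-methylacetamide
Product: 24 kadsurenin D, (1S,5S,6R,7R)-7-(3,4-dimethoxyphenyl)-3-methoxy-6-methyl-5-(prop-2-en-1-yl)bicyclo[3.2.1]oct-3-ene-2,8-dione, via lithium enolate 22 (not isolated), via chelated adduct 23 (not isolated)
Conditions: LiHMDS (1.3 equiv), PhMe–THF (10:1), −78 → 0 °C; then AcOH, −78 °C
Reagents that add atoms: none
Why: Proposed new method: the amide base removes C3–H, the only acidic proton of 21 (C1–H is a bridgehead hydrogen and C5 is quaternary), and the amide enolate expels C1 as a cyclopentanone enolate by cleaving the strained C1–C4 bond (retro-Michael, E1cB-type), after which enolate 22 attacks the amide carbonyl C2 through a lithium-bridged six-membered array to give the N,O-chelated adduct 23, which survives until the acidic quench and so shields the non-enolisable β-diketone from retro-Claisen cleavage; the closest known reaction types are the base-induced retro-Michael opening of strained 1,5-dicarbonyl cyclobutanes and the C-acylation of ketone lithium enolates by N-methoxy-N-methylamides; C1 rather than C5 should leave because carbanionic ring openings break the bond to the less alkylated carbon and the C7–aryl bond lies antiperiplanar to C1–C4, the lithium shared by the enolate oxygen and the C8 carbonyl should hold C2 over the ketone bridge so that the acrylamide forms with C2 cis to C5, and C1 is re-formed with the only configuration the bridged ring allows while C3 becomes sp2.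

Compound list
1 | but-2-yn-1-ol | CC#CCO | starting material
2 | allylmagnesium bromide (solution in Et2O) | C=CC[Mg]Br | starting material
3 | bromomagnesium (2Z)-3-(bromomagnesio)-2-(prop-2-en-1-yl)but-2-en-1-olate (vinylmagnesium chelate) | C/C([Mg]Br)=C(CC=C)/CO[Mg]Br | intermediate
4 | (2E)-2-(prop-2-en-1-yl)but-2-en-1-ol | C/C=C(CC=C)/CO | intermediate
5 | (2E)-2-(prop-2-en-1-yl)but-2-enal | C/C=C(CC=C)/C=O | intermediate
6 | (4R)-4-benzyl-1,3-oxazolidin-2-one | O=C1N[C@H](Cc2ccccc2)CO1 | starting material
7 | methoxyacetyl chloride | COCC(Cl)=O | starting material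
8 | (4R)-4-benzyl-3-(methoxyacetyl)-1,3-oxazolidin-2-one | COCC(=O)N1C(=O)OC[C@H]1Cc1ccccc1 | intermediate
9 | (Z)-dibutylboron enolate of 8 | CO/C=C(\OB(CCCC)CCCC)N1C(=O)OC[C@H]1Cc1ccccc1 | intermediate
10 | (4R)-4-benzyl-3-[(2R,3S,4E)-3-hydroxy-2-methoxy-4-(prop-2-en-1-yl)hex-4-enoyl]-1,3-oxazolidin-2-one | C/C=C(CC=C)/[C@H](O)[C@@H](OC)C(=O)N1C(=O)OC[C@H]1Cc1ccccc1 | intermediate
11 | (2R,3S,4E)-3-hydroxy-N,2-dimethoxy-N-methyl-4-(prop-2-en-1-yl)hex-4-enamide | C/C=C(CC=C)/[C@H](O)[C@@H](OC)C(=O)N(C)OC | intermediate
12 | (3,4-dimethoxyphenyl)acetic acid | COc1ccc(CC(=O)O)cc1OC | starting material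
13 | (2R,3S,4E)-2-methoxy-1-[methoxy(methyl)amino]-1-oxo-4-(prop-2-en-1-yl)hex-4-en-3-yl (3,4-dimethoxyphenyl)acetate | C/C=C(CC=C)/[C@H](OC(=O)Cc1ccc(OC)c(OC)c1)[C@@H](OC)C(=O)N(C)OC | intermediate
14 | (Z)-trimethylsilyl ketene acetal of 13 (aryl cis to OSiMe3) | C/C=C(CC=C)/[C@H](O/C(O[Si](C)(C)C)=C/c1ccc(OC)c(OC)c1)[C@@H](OC)C(=O)N(C)OC | intermediate
15 | trimethylsilyl ester of 16 | C[Si](C)(C)OC(=O)[C@H](c1ccc(OC)c(OC)c1)[C@@H](C)/C(CC=C)=C/[C@@H](OC)C(=O)N(C)OC | intermediate
16 | (2S,3R,4E,6R)-2-(3,4-dimethoxyphenyl)-6-methoxy-7-[methoxy(methyl)amino]-3-methyl-7-oxo-4-(prop-2-en-1-yl)hept-4-enoic acid | OC(=O)[C@H](c1ccc(OC)c(OC)c1)[C@@H](C)/C(CC=C)=C/[C@@H](OC)C(=O)N(C)OC | intermediate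
17 | diazomethane (ethereal solution from commercial N-methyl-N-nitroso-p-toluenesulfonamide) | C=[N+]=[N-] | starting material
18 | acid chloride of 16 | ClC(=O)[C@H](c1ccc(OC)c(OC)c1)[C@@H](C)/C(CC=C)=C/[C@@H](OC)C(=O)N(C)OC | intermediate
19 | (2R,3E,5R,6S)-8-diazo-6-(3,4-dimethoxyphenyl)-N,2-dimethoxy-N,5-dimethyl-7-oxo-4-(prop-2-en-1-yl)oct-3-enamide | [N-]=[N+]=CC(=O)[C@H](c1ccc(OC)c(OC)c1)[C@@H](C)/C(CC=C)=C/[C@@H](OC)C(=O)N(C)OC | intermediate
20 | ketene from 19 (C7 shifted from C8 to C1 with retention) | O=C=C[C@H](c1ccc(OC)c(OC)c1)[C@@H](C)/C(CC=C)=C/[C@@H](OC)C(=O)N(C)OC | intermediate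
21 | (2R)-2-[(1S,2R,3R,4R,6R)-3-(3,4-dimethoxyphenyl)-2-methyl-5-oxo-1-(prop-2-en-1-yl)bicyclo[2.1.1]hexan-6-yl]-N,2-dimethoxy-N-methylacetamide | C=CC[C@@]12C(=O)[C@@H]([C@H]1[C@@H](OC)C(=O)N(C)OC)[C@H](c1ccc(OC)c(OC)c1)[C@H]2C | intermediate
22 | lithium (3R,4R,5S)-3-(3,4-dimethoxyphenyl)-5-{(1E)-2-methoxy-3-[methoxy(methyl)amino]-3-oxoprop-1-en-1-yl}-4-methyl-5-(prop-2-en-1-yl)cyclopent-1-en-1-olate | C=CC[C@]1(/C=C(/OC)C(=O)N(C)OC)C(O[Li])=C[C@H](c2ccc(OC)c(OC)c2)[C@H]1C | intermediate
23 | lithium alkoxide of the C2 hemiaminal of 24 (N,O-chelated adduct; configuration at C2 not specified) | C=CC[C@]12C=C(OC)C(O[Li])(N(C)OC)[C@H](C1=O)[C@H](c1ccc(OC)c(OC)c1)[C@H]2C | intermediate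
24 | kadsurenin D, (1S,5S,6R,7R)-7-(3,4-dimethoxyphenyl)-3-methoxy-6-methyl-5-(prop-2-en-1-yl)bicyclo[3.2.1]oct-3-ene-2,8-dione | C=CC[C@]12C=C(OC)C(=O)[C@H](C1=O)[C@H](c1ccc(OC)c(OC)c1)[C@H]2C | target

Total step count: 10. Longest linear sequence: 9 (steps 1, 2, 4, 5, 6, 7, 8, 9, 10); step 3 prepares the second aldol partner.

Steps most likely to fail

1. Step 10 (proposed new method). The cage may open at the C4–C5 bond instead of C1–C4, since that path releases the more substituted enolate and more steric strain. The ring opening may also deliver the acrylamide with C2 trans to C5, so that the enolate cannot reach the amide carbonyl. Deprotonation at the hindered C3 may be slow enough for base attack on the N-methoxy group to compete. Fallback with known reactions, setting out from 21 and returning at 24: the relay is run stepwise. Brief treatment of 21 with LiHMDS at −78 °C and a cold acetic acid quench should stop after the retro-Michael step and give the ring-opened ketone, (2Z)-3-[(1S,2R,3S)-3-(3,4-dimethoxyphenyl)-2-methyl-5-oxo-1-(prop-2-en-1-yl)cyclopentyl]-N,2-dimethoxy-N-methylprop-2-enamide F1, whose structure also shows which cage bond has broken. Acetophenone-sensitised irradiation (350 nm) should equilibrate the acyclic alkene, since free rotation of the triplet outruns oxa-di-π-methane rearrangement, to a mixture containing the (2E)-isomer F2, which is separated while F1 is recycled. Deprotonation of F2 at C1, its only enolisable position, with LiHMDS gives enolate 22, and the known intramolecular acylation of a ketone enolate by a Weinreb amide followed by acidic quench should give 24. This sequence does not repair a C4–C5 opening.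

2. Step 9 (key step). The excited diazoketone may add as a carbene to the C5=C4 alkene or insert into C–H bonds before it rearranges. The ketene may dimerise or undergo an ene reaction because the C4 terminus is electron-poor. The cycloaddition may take the other alkene face (aryl over the C4 bridge), and C7 may epimerise in the diazoketone. Fallback, setting out from 19 and returning at 21: light and free carbene are removed from the ring-forming event. Silver benzoate and Et3N in aqueous THF should convert 19 by Wolff rearrangement into the homologous acid, (3S,4R,5E,7R)-3-(3,4-dimethoxyphenyl)-7-methoxy-8-[methoxy(methyl)amino]-4-methyl-8-oxo-5-(prop-2-en-1-yl)oct-5-enoic acid F3. 1-Chloro-N,N,2-trimethylprop-1-en-1-amine turns it into the acid chloride F4. Slow addition of F4 to Et3N in refluxing toluene generates the same ketene 20 by dehydrochlorination at a temperature at which it cyclises at once, the classical thermal protocol for intramolecular ketene–alkene cycloaddition, to give 21.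

3. Step 7. The enolate geometry may be incompletely controlled or a boat transition state may intervene, giving the C7 epimer. The free ester enolate may transfer its acyl group to the neighbouring amide or trigger loss of arylacetate before it is silylated. Fallback, setting out from 13 and returning at 16: soft enolisation replaces the metal amide. Dibutylboron triflate (2.2 equiv, one equivalent being held by the amide oxygen) and iPr2NEt in CH2Cl2 at −78 °C should enolise only the arylacetate to the O-dibutylboryl ketene acetal F5 (aryl cis to the boron-bound oxygen). This boron ester-enolate Claisen rearrangement proceeds below room temperature to the dibutylboryl ester F6, and aqueous work-up gives 16. No strong base and no free enolate are present at any point.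

Further compounds
F1 | step 10 | (2Z)-3-[(1S,2R,3S)-3-(3,4-dimethoxyphenyl)-2-methyl-5-oxo-1-(prop-2-en-1-yl)cyclopentyl]-N,2-dimethoxy-N-methylprop-2-enamide | C=CC[C@]1(/C=C(\OC)C(=O)N(C)OC)C(=O)C[C@H](c2ccc(OC)c(OC)c2)[C@H]1C
F2 | step 10 | (2E)-3-[(1S,2R,3S)-3-(3,4-dimethoxyphenyl)-2-methyl-5-oxo-1-(prop-2-en-1-yl)cyclopentyl]-N,2-dimethoxy-N-methylprop-2-enamide | C=CC[C@]1(/C=C(/OC)C(=O)N(C)OC)C(=O)C[C@H](c2ccc(OC)c(OC)c2)[C@H]1C
F3 | step 9 | (3S,4R,5E,7R)-3-(3,4-dimethoxyphenyl)-7-methoxy-8-[methoxy(methyl)amino]-4-methyl-8-oxo-5-(prop-2-en-1-yl)oct-5-enoic acid | OC(=O)C[C@H](c1ccc(OC)c(OC)c1)[C@@H](C)/C(CC=C)=C/[C@@H](OC)C(=O)N(C)OC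
F4 | step 9 | acid chloride of F3 | ClC(=O)C[C@H](c1ccc(OC)c(OC)c1)[C@@H](C)/C(CC=C)=C/[C@@H](OC)C(=O)N(C)OC
F5 | step 7 | (Z)-O-dibutylboryl ketene acetal of 13 | C/C=C(CC=C)/[C@H](O/C(OB(CCCC)CCCC)=C/c1ccc(OC)c(OC)c1)[C@@H](OC)C(=O)N(C)OC
F6 | step 7 | dibutylboryl ester of 16 | CCCCB(CCCC)OC(=O)[C@H](c1ccc(OC)c(OC)c1)[C@@H](C)/C(CC=C)=C/[C@@H](OC)C(=O)N(C)OC
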